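## Retrosynthetic overview
- **C7–C8 (key bond):** the carbonyl carbons of veratraldehyde 1 and acetaldehyde 2 are joined. Aldehyde 1 reacts as an enzyme-bound acyl anion (ThDP Breslow enaminol 3). This gives (R)-ketol 4 and sets C8 as the bond forms.
- **C8–OAr:** Mitsunobu inversion of 4 with 4-allyl-2,6-dimethoxyphenol 5, through oxyphosphonium 6, gives (S)-aryloxy ketone 7.
- **C7–H and C7–OAc:** chelation-controlled hydride addition to 7 gives erythro alcohol 8, which is acetylated in the same flask to maceneolignan H 9.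
- **Rings:** none is formed. Both arenes are bought intact, with the allyl group already in place.

Assumption: with neolignan numbering (C7 benzylic, C8 ether carbon) the SMILES decodes as (7R,8S), the erythro series; recombinant benzaldehyde lyase is treated as a catalyst, not a starting material.

## Route

Step 1
Reactants: 1 3,4-dimethoxybenzaldehyde (veratraldehyde); 2 acetaldehyde
Product: 4 (R)-1-(3,4-dimethoxyphenyl)-2-hydroxypropan-1-one, via ThDP Breslow enaminol 3 (not isolated)
Conditions: benzaldehyde lyase (BAL, Pseudomonas fluorescens, recombinant, cat.), ThDP (0.15 mM), MgSO4 (2.5 mM), KPi (50 mM, pH 7.5)/DMSO 4:1, 2 (5 equiv, fed in portions), 30 °C, 24–48 h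
Reagents that add atoms: none
Why: Enzymatic asymmetric cross-benzoin (acyloin) carboligation, in which the ThDP ylide adds to 1 and deprotonation gives enaminol 3, an acyl anion equivalent at C7, which attacks the carbonyl carbon of 2 on the face fixed by the BAL active site to give the (R)-2-hydroxypropiophenone series (typically >97% ee with meta/para-alkoxybenzaldehyde donors), self-condensation of 1 being reversible under the lyase.

Step 2
Reactants: 4 (R)-1-(3,4-dimethoxyphenyl)-2-hydroxypropan-1-one; 5 4-allyl-2,6-dimethoxyphenol (methoxyeugenol)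
Product: 7 (S)-2-(4-allyl-2,6-dimethoxyphenoxy)-1-(3,4-dimethoxyphenyl)propan-1-one, via alkoxyphosphonium phenoxide 6 (not isolated)
Conditions: PPh3 (1.5 equiv), DIAD (1.5 equiv), toluene/THF (0.5 M), 0 °C → rt
Reagents that add atoms: none
Why: Mitsunobu etherification, in which the phenoxide of 5 (pKa ≈ 10) displaces the C8 oxyphosphonium group of 6 in an SN2 step accelerated by the adjacent carbonyl, so C8 inverts cleanly from R to S as in lactate/phenol Mitsunobu couplings, and the near-neutral medium spares the epimerisable α-centre.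

Step 3
Reactants: 7 (S)-2-(4-allyl-2,6-dimethoxyphenoxy)-1-(3,4-dimethoxyphenyl)propan-1-one
Product: 9 maceneolignan H [(1R,2S)-2-(4-allyl-2,6-dimethoxyphenoxy)-1-(3,4-dimethoxyphenyl)propyl acetate], via erythro alcohol 8 (not isolated)
Conditions: LiAlH4 (0.6 equiv), Et2O/THF 4:1, −78 °C, 1 h; then pyridine (5 equiv), DMAP (0.5 equiv), Ac2O (8 equiv), −78 °C → rt, same flask; Rochelle salt work-up
Reagents that add atoms: acetic anhydride, CC(=O)OC(C)=O
Why: Cram-chelate (chelation-controlled) 1,2-induction followed by Rychnovsky-type reductive acetylation, in which Li+ bridges the C=O and the C8 aryloxy oxygen (helped by an ortho-OMe) so that hydride enters from the C8–H face to give the erythro (7R) alkoxide, which DMAP/Ac2O traps directly, while C8, the aryl ethers and the allyl group are untouched.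

## Compound list
1 | 3,4-dimethoxybenzaldehyde (veratraldehyde) | COc1ccc(C=O)cc1OC | starting material
2 | acetaldehyde | CC=O | starting material
3 | ThDP Breslow enaminol of 1 (enzyme-bound 2-[(3,4-dimethoxyphenyl)(hydroxy)methylidene]thiazoline of thiamine diphosphate) | Cc1ncc(CN2C(C)=C(CCOP(=O)(O)OP(=O)(O)O)SC2=C(O)c3ccc(OC)c(OC)c3)c(N)n1 | intermediate
4 | (R)-1-(3,4-dimethoxyphenyl)-2-hydroxypropan-1-one | C[C@@H](O)C(=O)c1ccc(OC)c(OC)c1 | intermediate
5 | 4-allyl-2,6-dimethoxyphenol (methoxyeugenol) | C=CCc1cc(OC)c(O)c(OC)c1 | starting material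
6 | (R)-[1-(3,4-dimethoxyphenyl)-1-oxopropan-2-yl]oxytriphenylphosphonium 4-allyl-2,6-dimethoxyphenoxide | C[C@@H](O[P+](c1ccccc1)(c1ccccc1)c1ccccc1)C(=O)c1ccc(OC)c(OC)c1.C=CCc1cc(OC)c([O-])c(OC)c1 | intermediate
7 | (S)-2-(4-allyl-2,6-dimethoxyphenoxy)-1-(3,4-dimethoxyphenyl)propan-1-one | C=CCc1cc(OC)c(O[C@@H](C)C(=O)c2ccc(OC)c(OC)c2)c(OC)c1 | intermediate
8 | (1R,2S)-2-(4-allyl-2,6-dimethoxyphenoxy)-1-(3,4-dimethoxyphenyl)propan-1-ol (erythro; present in the flask as its Li/Al alkoxide, drawn as the alcohol) | C=CCc1cc(OC)c(O[C@@H](C)[C@H](O)c2ccc(OC)c(OC)c2)c(OC)c1 | intermediate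
9 | maceneolignan H, (1R,2S)-2-(4-allyl-2,6-dimethoxyphenoxy)-1-(3,4-dimethoxyphenyl)propyl acetate | C=CCc1cc(OC)c(O[C@@H](C)[C@H](OC(C)=O)c2ccc(OC)c(OC)c2)c(OC)c1 | target

## Step count and risk
Total step count: 3. Longest linear sequence: 3 (1 → 4 → 7 → 9).

**Most likely to fail, first: step 2.**
- **Risk:** the phenol is flanked by two methoxy groups, and the carbinol is α to an aryl ketone. Slow substitution or partial epimerisation at C8 could result.
- **Fallback:** it sets out from 4 and replaces the redox condensation by separate activation and Williamson-type displacement. Mesylation (MsCl, Et3N, CH2Cl2, −20 °C) gives (R)-1-(3,4-dimethoxyphenyl)-1-oxopropan-2-yl methanesulfonate F5. The pre-formed phenoxide of 5 (K2CO3, MeCN, 0 °C) then displaces the mesylate with inversion, the same SN2 that α-halo propiophenones undergo with phenoxides. The fallback comes back to the route at 7.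

**Second: step 1.**
- **Risk:** 1 must be accepted as the donor, acetaldehyde slowly deactivates the enzyme, and the ee depends wholly on the active site.
- **Fallback:** it sets out from 1 and keeps the acyl anion logic, but moves the stereochemical decision to a reagent-controlled reduction.
  - Propane-1,3-dithiol with BF3·OEt2 gives 2-(3,4-dimethoxyphenyl)-1,3-dithiane F1.
  - n-BuLi (THF, −78 °C) gives 2-lithio-2-(3,4-dimethoxyphenyl)-1,3-dithiane F2.
  - N-Methoxy-N-methylacetamide acylates it to 1-[2-(3,4-dimethoxyphenyl)-1,3-dithian-2-yl]ethan-1-one F3.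
  - (S)-Me-CBS/BH3·SMe2 (large dithianyl against small methyl) reduces this to (R)-1-[2-(3,4-dimethoxyphenyl)-1,3-dithian-2-yl]ethan-1-ol F4.
  - Alkylative hydrolysis (MeI, CaCO3, aq. MeCN) unmasks the ketone, and the fallback comes back to the route at 4.

**Third: step 3.**
- **Risk:** an aryl ether is a weaker chelating donor than an alkyl ether, so the erythro:threo ratio may be only moderate. In addition, the trapping has to run on an aluminium alkoxide.
- **Fallback:** it sets out from 7 and deliberately makes the other diastereomer. A non-chelating Felkin–Anh reduction (L-Selectride, THF, −78 °C) gives (1S,2S)-2-(4-allyl-2,6-dimethoxyphenoxy)-1-(3,4-dimethoxyphenyl)propan-1-ol F6, which is isolated and purified. A Mitsunobu esterification with acetic acid (PPh3, DIAD, toluene, 0 °C) then inverts C7 to R and installs the acetate in one operation. The fallback comes back to the route at 9.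

## Further compounds
F1 | step 1 | 2-(3,4-dimethoxyphenyl)-1,3-dithiane | COc1ccc(C2SCCCS2)cc1OC
F2 | step 1 | 2-lithio-2-(3,4-dimethoxyphenyl)-1,3-dithiane | [Li]C1(c2ccc(OC)c(OC)c2)SCCCS1
F3 | step 1 | 1-[2-(3,4-dimethoxyphenyl)-1,3-dithian-2-yl]ethan-1-one | CC(=O)C1(c2ccc(OC)c(OC)c2)SCCCS1
F4 | step 1 | (R)-1-[2-(3,4-dimethoxyphenyl)-1,3-dithian-2-yl]ethan-1-ol | C[C@@H](O)C1(c2ccc(OC)c(OC)c2)SCCCS1
F5 | step 2 | (R)-1-(3,4-dimethoxyphenyl)-1-oxopropan-2-yl methanesulfonate | C[C@@H](OS(C)(=O)=O)C(=O)c1ccc(OC)c(OC)c1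
F6 | step 3 | (1S,2S)-2-(4-allyl-2,6-dimethoxyphenoxy)-1-(3,4-dimethoxyphenyl)propan-1-ol (threo) | C=CCc1cc(OC)c(O[C@@H](C)[C@@H](O)c2ccc(OC)c(OC)c2)c(OC)c1
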